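The furanone ring (O, C3, C2, C1, C10) is disconnected at C1–C2 and O–C10, with C1 parked as a seven-membered lactone on O6. In the key step the C2 enolate of a (Z)-enone methyl ketone attacks that lactone carbonyl; the bicyclic hemiketal fragments to the ten-membered 1,3-dione (C1–C2), whose C3 enolate oxygen displaces a tertiary mesylate at C10 (O–C10), and the released O6 alkoxide closes the butyrolactone. The step exploits the (Z)-C4=C5 alkene, which holds C2 beside the O6-bound acyl carbon, and the 1,3-dicarbonyl relationship C1/C3 of the furanone. The precursor is a citramalate-derived oxepanone carrying the C10 mesylate, the C6 enone and the C7 acrylate.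

Key step: step 12

Remark: germacrane numbering of the target is used for all intermediates (C1 ketone, C2=C3 furanone alkene, C4=C5 ring alkene, C6 lactone carbinol, C8 ester carbinol, C10 quaternary ether carbon, C11–C13 methylene lactone).
Assumption: the indium-mediated addition of step 7 is taken to be syn-selective, as is usual for γ-substituted 2-(bromomethyl)acrylates; C6 is then corrected by the invertive ring closure of step 9.
Assumption: in step 3 the ligand antipode is the one that gives the (4S)-carbinol; the label (S,S) stands for that choice.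

Step 1
Reactants: 1 (S)-citramalic acid
Product: 2 2-[(4S)-2,2,4-trimethyl-5-oxo-1,3-dioxolan-4-yl]acetic acid
Conditions: 2,2-dimethoxypropane, p-TsOH (cat.), CH2Cl2, rt
Reagents that add atoms: 2,2-dimethoxypropane, COC(C)(C)OC
Why: Acid-catalysed acetonide formation should engage the α-hydroxy acid as the five-membered dioxolanone in preference to a six-membered dioxanone, so C1 and O10 are masked together as an activated acyl group while the C8 carboxyl stays free and the stereocentre is not touched.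

Step 2
Reactants: 2 2-[(4S)-2,2,4-trimethyl-5-oxo-1,3-dioxolan-4-yl]acetic acid
Product: 4 2-[(4S)-2,2,4-trimethyl-5-oxo-1,3-dioxolan-4-yl]acetaldehyde, via acid chloride 3 (not isolated)
Conditions: (COCl)2, DMF (cat.), CH2Cl2, 0 °C to rt; then H2 (1 atm), Pd/BaSO4, 2,6-lutidine, THF, rt
Reagents that add atoms: none
Why: Rosenmund reduction, in which the acid chloride of the free carboxyl is hydrogenolysed over poisoned palladium to the aldehyde, should leave the dioxolanone intact.

Step 3
Reactants: 4 2-[(4S)-2,2,4-trimethyl-5-oxo-1,3-dioxolan-4-yl]acetaldehyde; 5 tert-butyl 2-(bromomethyl)prop-2-enoate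
Product: 6 tert-butyl (4S)-2-methylidene-4-[(triethylsilyl)oxy]-5-[(4S)-2,2,4-trimethyl-5-oxo-1,3-dioxolan-4-yl]pentanoate
Conditions: CrCl2 (10 mol %), (S,S)-3,6-di-tert-butyl-1,8-bis(4-isopropyl-4,5-dihydrooxazol-2-yl)-9H-carbazole (12 mol %), Mn powder, Et3SiCl, i-Pr2NEt, THF, rt
Reagents that add atoms: chlorotriethylsilane, CC[Si](Cl)(CC)CC
Why: In this catalytic asymmetric Nozaki–Hiyama 2-(alkoxycarbonyl)allylation the allylchromium species adds through its γ-carbon, the tridentate ligand selects the aldehyde face that sets C8, and Et3SiCl turns the catalyst over and releases the carbinol as its silyl ether, so no free γ-hydroxyl can open the dioxolanone and the tert-butyl ester cannot lactonise.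

Step 4
Reactants: 6 tert-butyl (4S)-2-methylidene-4-[(triethylsilyl)oxy]-5-[(4S)-2,2,4-trimethyl-5-oxo-1,3-dioxolan-4-yl]pentanoate
Product: 7 tert-butyl (2Z,4R)-2-(bromomethyl)-4-[(triethylsilyl)oxy]-5-[(4S)-2,2,4-trimethyl-5-oxo-1,3-dioxolan-4-yl]pent-2-enoate
Conditions: NBS, AIBN (cat.), K2CO3, PhCF3, 80 °C
Reagents that add atoms: N-bromosuccinimide, O=C1CCC(=O)N1Br
Why: Wohl–Ziegler bromination should abstract the weakest (allylic C7) hydrogen and brominate the delocalised radical at its primary terminus, which re-arms C7 as a nucleophilic site; a transposed secondary bromide would give the same allylindium species in step 7.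

Step 5
Reactants: 8 but-2-yn-1-ol
Product: 9 (2Z)-3-iodobut-2-en-1-ol
Conditions: NaAlH2(OCH2CH2OMe)2, THF, 0 °C to rt; then I2, −78 °C to 0 °C
Reagents that add atoms: iodine, II
Why: Hydroxyl-directed trans-hydroalumination of the propargylic alcohol places aluminium on the distal alkyne carbon, and iodinolysis with retention should give the (Z)-iodoalkene with iodine cis to CH2OH.

Step 6
Reactants: 9 (2Z)-3-iodobut-2-en-1-ol
Product: 10 (2Z)-3-iodobut-2-enal
Conditions: MnO2, CH2Cl2, rt
Reagents that add atoms: none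
Why: Allylic alcohol oxidation with activated MnO2 under neutral conditions should give the enal without loss of the (Z)-geometry.

Step 7
Reactants: 7 tert-butyl (2Z,4R)-2-(bromomethyl)-4-[(triethylsilyl)oxy]-5-[(4S)-2,2,4-trimethyl-5-oxo-1,3-dioxolan-4-yl]pent-2-enoate; 10 (2Z)-3-iodobut-2-enal
Product: 11 tert-butyl (3S,4R)-3-[(1R,2Z)-1-hydroxy-3-iodobut-2-en-1-yl]-2-methylidene-4-[(triethylsilyl)oxy]-5-[(4S)-2,2,4-trimethyl-5-oxo-1,3-dioxolan-4-yl]pentanoate
Conditions: In powder, THF/H2O, rt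
Reagents that add atoms: none
Why: In this Barbier allylation the allylindium adds through C7 and regenerates the exocyclic methylene; syn simple selectivity is expected from a cyclic transition state, and the C7 face should be set by C8 (C8–H eclipsing the alkene to minimise allylic 1,3-strain, attack anti to the C9 branch), while the vinyl iodide, dioxolanone and tert-butyl ester stay inert.

Step 8
Reactants: 11 tert-butyl (3S,4R)-3-[(1R,2Z)-1-hydroxy-3-iodobut-2-en-1-yl]-2-methylidene-4-[(triethylsilyl)oxy]-5-[(4S)-2,2,4-trimethyl-5-oxo-1,3-dioxolan-4-yl]pentanoate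
Product: 12 (2S,4R,5S,6R,7Z)-5-[3-(tert-butoxy)-3-oxoprop-1-en-2-yl]-2,6-dihydroxy-8-iodo-2-methyl-4-[(triethylsilyl)oxy]non-7-enoic acid
Conditions: LiOH, THF/H2O, 0 °C; then dilute HCl to pH 4
Reagents that add atoms: lithium hydroxide, [Li+].[OH-]
Why: Ester hydrolysis at the activated dioxolanone carbonyl, followed by loss of acetone from the hemiketal, should leave the hindered tert-butyl ester, the silyl ether and the C10 configuration untouched.

Step 9
Reactants: 12 (2S,4R,5S,6R,7Z)-5-[3-(tert-butoxy)-3-oxoprop-1-en-2-yl]-2,6-dihydroxy-8-iodo-2-methyl-4-[(triethylsilyl)oxy]non-7-enoic acid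
Product: 13 tert-butyl 2-[(3S,5R,6S,7S)-3-hydroxy-7-[(1Z)-2-iodoprop-1-en-1-yl]-3-methyl-2-oxo-5-[(triethylsilyl)oxy]oxepan-6-yl]prop-2-enoate
Conditions: PPh3, DIAD, toluene/THF (0.005 M), 0 °C to rt
Reagents that add atoms: none
Why: In this Mitsunobu lactonisation the C6 oxyphosphonium ion is displaced by the C1 carboxylate with inversion, which should turn the syn adduct into the C6 configuration of the target and install the seven-membered O6–C1 lactone; the tertiary C10 hydroxyl is not activated.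

Step 10
Reactants: 13 tert-butyl 2-[(3S,5R,6S,7S)-3-hydroxy-7-[(1Z)-2-iodoprop-1-en-1-yl]-3-methyl-2-oxo-5-[(triethylsilyl)oxy]oxepan-6-yl]prop-2-enoate
Product: 15 tert-butyl 2-[(3S,5R,6S,7R)-3-hydroxy-3-methyl-7-[(1Z)-2-methyl-3-oxobut-1-en-1-yl]-2-oxo-5-[(triethylsilyl)oxy]oxepan-6-yl]prop-2-enoate, via 2-ethoxydiene 14 (not isolated)
Conditions: tributyl(1-ethoxyvinyl)stannane, Pd(PPh3)4 (5 mol %), CuI, DMF, 50 °C; then 0.1 M HCl, THF, 0 °C
Reagents that add atoms: tributyl(1-ethoxyvinyl)stannane, C=C(OCC)[Sn](CCCC)(CCCC)CCCC; water, O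
Why: Stille coupling with retention of alkene geometry and hydrolysis of the enol ether should unveil the (Z)-enone methyl ketone only after O6 is acylated, so no cyclic hemiketal or furan can form.

Step 11
Reactants: 15 tert-butyl 2-[(3S,5R,6S,7R)-3-hydroxy-3-methyl-7-[(1Z)-2-methyl-3-oxobut-1-en-1-yl]-2-oxo-5-[(triethylsilyl)oxy]oxepan-6-yl]prop-2-enoate
Product: 16 tert-butyl 2-[(3S,5R,6S,7R)-3-methyl-7-[(1Z)-2-methyl-3-oxobut-1-en-1-yl]-3-[(methylsulfonyl)oxy]-2-oxo-5-[(triethylsilyl)oxy]oxepan-6-yl]prop-2-enoate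
Conditions: MsCl, Et3N, DMAP (cat.), CH2Cl2, −20 °C to 0 °C
Reagents that add atoms: methanesulfonyl chloride, CS(=O)(=O)Cl
Why: Sulfonylation of the tertiary α-hydroxy lactone (via sulfene) forms only an O–S bond, so C10 should keep its (S) configuration and become an electrophile.

Step 12
Reactants: 16 tert-butyl 2-[(3S,5R,6S,7R)-3-methyl-7-[(1Z)-2-methyl-3-oxobut-1-en-1-yl]-3-[(methylsulfonyl)oxy]-2-oxo-5-[(triethylsilyl)oxy]oxepan-6-yl]prop-2-enoate
Product: 19 (4Z,6R,7S,8R,10R)-3,10-epoxy-1-oxo-8-[(triethylsilyl)oxy]germacra-2,4,11(13)-trien-12,6-olide, via ten-membered diketone 17 (not isolated), via furanone carbinol 18 (not isolated)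
Conditions: LiN(SiMe3)2 (1.05 equiv), THF, −78 °C to 0 °C; then t-BuOK (0.2 equiv), 0 °C
Reagents that add atoms: none
Why: Proposed new method: LiN(SiMe3)2 forms the cross-conjugated C2 enolate of the methyl ketone, which the (Z)-C4=C5 alkene holds beside the O6–C1 lactone carbonyl, so it should add through a seven-membered transition state and the bicyclo[4.4.1] hemiketal alkoxide should collapse with loss of the allylic O6 alkoxide (C1–C2 bond, 17); the diketonate oxygen on C3 then displaces the tertiary α-keto mesylate at C10 (O–C10 bond, 18), and catalytic alkoxide lactonises O6 onto the tert-butyl ester (19). The closest known reaction types are the Baker–Venkataraman O-to-C acyl transfer, ring enlargement by side-chain incorporation and the base cyclisation of α'-halo 1,3-diketones to 3(2H)-furanones, but a ring-expanding Claisen acylation on a lactone of this kind has not been shown. The ten-membered ring is closed by fragmentation of the bicyclic hemiketal (seven to ten), the furanone by a transannular 5-exo-tet displacement and the butyrolactone by 5-exo-trig transesterification. C10 is the only stereocentre changed and is set by inversion of the citramalate-derived (S)-mesylate, while C6, C7 and C8 are untouched and the C2=C3 geometry is fixed by the five-membered ring. The step needs C-acylation at C1 rather than Michael addition to the acrylate or enolisation elsewhere, which the seven- versus eight-membered transition state, the kinetic acidity of the methyl ketone and the hindered tert-butyl acrylate should secure. It also needs substitution rather than elimination or ionisation at C10, which intramolecular five-ring delivery of the enolate oxygen and the carbonyl-destabilised cation should favour.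

Step 13
Reactants: 19 (4Z,6R,7S,8R,10R)-3,10-epoxy-1-oxo-8-[(triethylsilyl)oxy]germacra-2,4,11(13)-trien-12,6-olide
Product: 20 (4Z,6R,7R,8R,10R)-3,10-epoxy-8-hydroxy-1-oxogermacra-2,4,11(13)-trien-12,6-olide
Conditions: HF·pyridine, pyridine, THF, 0 °C
Reagents that add atoms: none
Why: Fluoride-mediated desilylation of the secondary triethylsilyl ether under buffered conditions should leave the methylene lactone and the furanone intact.

Step 14
Reactants: 20 (4Z,6R,7R,8R,10R)-3,10-epoxy-8-hydroxy-1-oxogermacra-2,4,11(13)-trien-12,6-olide; 21 (2S)-2-methylbutanoic acid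
Product: 22 (4Z,6R,7R,8R,10R)-3,10-epoxy-1-oxogermacra-2,4,11(13)-trien-12,6-olid-8-yl (2S)-2-methylbutanoate
Conditions: EDC·HCl, DMAP, CH2Cl2, 0 °C to rt
Reagents that add atoms: none
Why: Steglich esterification acylates O8 with retention at C8, and the (S)-α-stereocentre of the acid should not enolise under carbodiimide activation.

Compound list
1 | (S)-citramalic acid, (2S)-2-hydroxy-2-methylbutanedioic acid | C[C@](O)(CC(=O)O)C(=O)O | starting material
2 | 2-[(4S)-2,2,4-trimethyl-5-oxo-1,3-dioxolan-4-yl]acetic acid | C[C@@]1(CC(=O)O)OC(C)(C)OC1=O | intermediate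
3 | 2-[(4S)-2,2,4-trimethyl-5-oxo-1,3-dioxolan-4-yl]acetyl chloride (not isolated) | C[C@@]1(CC(=O)Cl)OC(C)(C)OC1=O | intermediate
4 | 2-[(4S)-2,2,4-trimethyl-5-oxo-1,3-dioxolan-4-yl]acetaldehyde | C[C@@]1(CC=O)OC(C)(C)OC1=O | intermediate
5 | tert-butyl 2-(bromomethyl)prop-2-enoate | C=C(CBr)C(=O)OC(C)(C)C | starting material
6 | tert-butyl (4S)-2-methylidene-4-[(triethylsilyl)oxy]-5-[(4S)-2,2,4-trimethyl-5-oxo-1,3-dioxolan-4-yl]pentanoate | C=C(C[C@H](O[Si](CC)(CC)CC)C[C@]1(C)OC(C)(C)OC1=O)C(=O)OC(C)(C)C | intermediate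
7 | tert-butyl (2Z,4R)-2-(bromomethyl)-4-[(triethylsilyl)oxy]-5-[(4S)-2,2,4-trimethyl-5-oxo-1,3-dioxolan-4-yl]pent-2-enoate | BrC/C(=C\[C@H](O[Si](CC)(CC)CC)C[C@]1(C)OC(C)(C)OC1=O)C(=O)OC(C)(C)C | intermediate
8 | but-2-yn-1-ol | CC#CCO | starting material
9 | (2Z)-3-iodobut-2-en-1-ol | C/C(I)=C/CO | intermediate
10 | (2Z)-3-iodobut-2-enal | C/C(I)=C/C=O | intermediate
11 | tert-butyl (3S,4R)-3-[(1R,2Z)-1-hydroxy-3-iodobut-2-en-1-yl]-2-methylidene-4-[(triethylsilyl)oxy]-5-[(4S)-2,2,4-trimethyl-5-oxo-1,3-dioxolan-4-yl]pentanoate | C/C(I)=C/[C@H](O)[C@H](C(=C)C(=O)OC(C)(C)C)[C@H](O[Si](CC)(CC)CC)C[C@]1(C)OC(C)(C)OC1=O | intermediate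
12 | (2S,4R,5S,6R,7Z)-5-[3-(tert-butoxy)-3-oxoprop-1-en-2-yl]-2,6-dihydroxy-8-iodo-2-methyl-4-[(triethylsilyl)oxy]non-7-enoic acid | C/C(I)=C/[C@H](O)[C@H](C(=C)C(=O)OC(C)(C)C)[C@H](O[Si](CC)(CC)CC)C[C@](C)(O)C(=O)O | intermediate
13 | tert-butyl 2-[(3S,5R,6S,7S)-3-hydroxy-7-[(1Z)-2-iodoprop-1-en-1-yl]-3-methyl-2-oxo-5-[(triethylsilyl)oxy]oxepan-6-yl]prop-2-enoate | O=C1O[C@H](/C=C(/C)I)[C@H](C(=C)C(=O)OC(C)(C)C)[C@H](O[Si](CC)(CC)CC)C[C@]1(C)O | intermediate
14 | 2-ethoxydiene: as 13 with 1-ethoxyvinyl in place of iodine (not isolated) | O=C1O[C@H](/C=C(/C)C(=C)OCC)[C@H](C(=C)C(=O)OC(C)(C)C)[C@H](O[Si](CC)(CC)CC)C[C@]1(C)O | intermediate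
15 | tert-butyl 2-[(3S,5R,6S,7R)-3-hydroxy-3-methyl-7-[(1Z)-2-methyl-3-oxobut-1-en-1-yl]-2-oxo-5-[(triethylsilyl)oxy]oxepan-6-yl]prop-2-enoate | O=C1O[C@H](/C=C(/C)C(C)=O)[C@H](C(=C)C(=O)OC(C)(C)C)[C@H](O[Si](CC)(CC)CC)C[C@]1(C)O | intermediate
16 | tert-butyl 2-[(3S,5R,6S,7R)-3-methyl-7-[(1Z)-2-methyl-3-oxobut-1-en-1-yl]-3-[(methylsulfonyl)oxy]-2-oxo-5-[(triethylsilyl)oxy]oxepan-6-yl]prop-2-enoate | O=C1O[C@H](/C=C(/C)C(C)=O)[C@H](C(=C)C(=O)OC(C)(C)C)[C@H](O[Si](CC)(CC)CC)C[C@]1(C)OS(C)(=O)=O | intermediate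
17 | tert-butyl (4Z,6R,7S,8R,10S)-6-hydroxy-10-[(methylsulfonyl)oxy]-1,3-dioxo-8-[(triethylsilyl)oxy]germacra-4,11(13)-dien-12-oate (not isolated) | O=C1CC(=O)/C(C)=C\[C@@H](O)[C@H](C(=C)C(=O)OC(C)(C)C)[C@H](O[Si](CC)(CC)CC)C[C@]1(C)OS(C)(=O)=O | intermediate
18 | tert-butyl (4Z,6R,7S,8R,10R)-3,10-epoxy-6-hydroxy-1-oxo-8-[(triethylsilyl)oxy]germacra-2,4,11(13)-trien-12-oate (not isolated) | C=C(C(=O)OC(C)(C)C)[C@H]1[C@H](O)/C=C(/C)C2=CC(=O)[C@@](C)(C[C@H]1O[Si](CC)(CC)CC)O2 | intermediate
19 | (4Z,6R,7S,8R,10R)-3,10-epoxy-1-oxo-8-[(triethylsilyl)oxy]germacra-2,4,11(13)-trien-12,6-olide | C=C1C(=O)O[C@@H]2/C=C(/C)C3=CC(=O)[C@@](C)(C[C@@H](O[Si](CC)(CC)CC)[C@@H]12)O3 | intermediate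
20 | (4Z,6R,7R,8R,10R)-3,10-epoxy-8-hydroxy-1-oxogermacra-2,4,11(13)-trien-12,6-olide | C=C1C(=O)O[C@@H]2/C=C(/C)C3=CC(=O)[C@@](C)(C[C@@H](O)[C@@H]12)O3 | intermediate
21 | (2S)-2-methylbutanoic acid | CC[C@H](C)C(=O)O | starting material
22 | CNP0174601.1, (4Z,6R,7R,8R,10R)-3,10-epoxy-1-oxogermacra-2,4,11(13)-trien-12,6-olid-8-yl (2S)-2-methylbutanoate | C=C1C(=O)O[C@@H]2/C=C(/C)C3=CC(=O)[C@@](C)(C[C@@H](OC(=O)[C@@H](C)CC)[C@@H]12)O3 | target

Total step count: 14. Longest linear sequence: 12 steps (steps 1–4 and 7–14, from 1 to 22); steps 5 and 6 make the side fragment 10.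

Steps most likely to fail

Step 12 (proposed new method). The C2 enolate may fail to add to the hindered lactone carbonyl. The hemiketal alkoxide may instead close an epoxide onto C10, the mesylate may eliminate, or C10 may ionise and lose stereochemical fidelity. The second stage can also be run separately on isolated 18. The fallback uses known reactions only. It sets out from 10 and 6 and returns at 18, which is lactonised to 19 with catalytic t-BuOK as in the second stage of step 12. Acetalisation of 10 (HC(OMe)3, PPTS, MeOH) gives (2Z)-3-iodo-1,1-dimethoxybut-2-ene F1. Stille coupling with tributyl(1-ethoxyvinyl)stannane and hydrolysis of the enol ether on wet silica give (3Z)-5,5-dimethoxy-3-methylpent-3-en-2-one F2. Methanolysis of the dioxolanone of 6 (NaOMe, MeOH, 0 °C) gives the hydroxy methyl ester F3, and MsCl/Et3N gives the mesylate F4. Claisen condensation of the lithium enolate of F2 (LiN(SiMe3)2, THF, −78 °C) with F4 gives the open-chain mesyloxy diketone F5, which K2CO3 in DMF cyclises with inversion at C10 to the furanone acetal F6. Wohl–Ziegler bromination (NBS, AIBN) gives the allylic bromide acetal F7, and oxalic acid in wet THF gives the bromo enal F8. CrCl2 in THF at high dilution then closes the ten-membered ring by intramolecular Nozaki–Hiyama allylation (C6–C7) to 18.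

Step 7. Simple or facial diastereoselection may be poor in the addition of the equilibrating allylindium species, and the silyloxy group may undergo 1,4-elimination. The fallback replaces the Barbier reaction by an allylboration through a closed six-membered transition state. It sets out from 7 and returns at 11. Borylation of 7 (B2pin2, Pd2(dba)3, THF) gives the allylboronate F9, which is heated with 10 (toluene, 80 °C, or Sc(OTf)3 catalysis at rt) and worked up with aqueous NaHCO3 to give 11.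

Step 9. The activated, hindered allylic C6 centre may eliminate or undergo allylic transposition, the acid may be activated instead (ring closure with retention), or oligomers may form. The fallback inverts C6 first and closes the lactone with retention. It sets out from 11 and returns at 13. Dess–Martin oxidation of 11 gives the enone F10. CBS reduction with the matching oxazaborolidine gives the C6-epimeric alcohol F11, and LiOH (THF/H2O, 0 °C) gives the C6-epimeric dihydroxy acid F12. Yamaguchi lactonisation (2,4,6-trichlorobenzoyl chloride, Et3N; then DMAP, toluene, high dilution) then gives 13.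

Further compounds
F1 | step 12 | (2Z)-3-iodo-1,1-dimethoxybut-2-ene | C/C(I)=C/C(OC)OC
F2 | step 12 | (3Z)-5,5-dimethoxy-3-methylpent-3-en-2-one | CC(=O)/C(C)=C\C(OC)OC
F3 | step 12 | 1-tert-butyl 7-methyl (4S,6S)-6-hydroxy-6-methyl-2-methylidene-4-[(triethylsilyl)oxy]heptanedioate | C=C(C[C@H](O[Si](CC)(CC)CC)C[C@](C)(O)C(=O)OC)C(=O)OC(C)(C)C
F4 | step 12 | 1-tert-butyl 7-methyl (4S,6S)-6-methyl-2-methylidene-6-[(methylsulfonyl)oxy]-4-[(triethylsilyl)oxy]heptanedioate | C=C(C[C@H](O[Si](CC)(CC)CC)C[C@](C)(OS(C)(=O)=O)C(=O)OC)C(=O)OC(C)(C)C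
F5 | step 12 | open-chain mesyloxy 1,3-diketone: tert-butyl (4Z,8S,10S)-6,6-dimethoxy-10-[(methylsulfonyl)oxy]-1,3-dioxo-8-[(triethylsilyl)oxy]-6,7-secogermacra-4,11(13)-dien-12-oate | COC(OC)/C=C(/C)C(=O)CC(=O)[C@@](C)(OS(C)(=O)=O)C[C@@H](O[Si](CC)(CC)CC)CC(=C)C(=O)OC(C)(C)C
F6 | step 12 | furanone acetal: tert-butyl (4Z,8S,10R)-3,10-epoxy-6,6-dimethoxy-1-oxo-8-[(triethylsilyl)oxy]-6,7-secogermacra-2,4,11(13)-trien-12-oate | COC(OC)/C=C(/C)C1=CC(=O)[C@@](C)(C[C@@H](O[Si](CC)(CC)CC)CC(=C)C(=O)OC(C)(C)C)O1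
F7 | step 12 | allylic bromide acetal: tert-butyl (4Z,7Z,8R,10R)-13-bromo-3,10-epoxy-6,6-dimethoxy-1-oxo-8-[(triethylsilyl)oxy]-6,7-secogermacra-2,4,7(11)-trien-12-oate | COC(OC)/C=C(/C)C1=CC(=O)[C@@](C)(C[C@@H](O[Si](CC)(CC)CC)/C=C(\CBr)C(=O)OC(C)(C)C)O1
F8 | step 12 | bromo enal: tert-butyl (4Z,7Z,8R,10R)-13-bromo-3,10-epoxy-1,6-dioxo-8-[(triethylsilyl)oxy]-6,7-secogermacra-2,4,7(11)-trien-12-oate | O=C/C=C(/C)C1=CC(=O)[C@@](C)(C[C@@H](O[Si](CC)(CC)CC)/C=C(\CBr)C(=O)OC(C)(C)C)O1
F9 | step 7 | allylboronate: tert-butyl (2E,4R)-2-[(4,4,5,5-tetramethyl-1,3,2-dioxaborolan-2-yl)methyl]-4-[(triethylsilyl)oxy]-5-[(4S)-2,2,4-trimethyl-5-oxo-1,3-dioxolan-4-yl]pent-2-enoate (same alkene geometry as 7) | CC1(C)OB(C/C(=C\[C@H](O[Si](CC)(CC)CC)C[C@]2(C)OC(C)(C)OC2=O)C(=O)OC(C)(C)C)OC1(C)C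
F10 | step 9 | enone: 11 with the C6 carbinol oxidised to the ketone | C/C(I)=C/C(=O)[C@H](C(=C)C(=O)OC(C)(C)C)[C@H](O[Si](CC)(CC)CC)C[C@]1(C)OC(C)(C)OC1=O
F11 | step 9 | C6 epimer of 11 | C/C(I)=C/[C@@H](O)[C@H](C(=C)C(=O)OC(C)(C)C)[C@H](O[Si](CC)(CC)CC)C[C@]1(C)OC(C)(C)OC1=O
F12 | step 9 | C6 epimer of 12 | C/C(I)=C/[C@@H](O)[C@H](C(=C)C(=O)OC(C)(C)C)[C@H](O[Si](CC)(CC)CC)C[C@](C)(O)C(=O)O
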